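(The constants belong to no real substance; the run is a simulation.)

Two neighbours differ from the flask in the charge of starting material, with the time and the rest of the recipe held.

starting material 0.050 M; gas 17 mM (held); time 12 min

    starting material + partner → target (k1 = 1.70 /M/s)
    2 starting material → side product (k2 = 0.276 /M/s)
    gas ⇌ partner, rate k3*(csat - [partner]) (k3 = 0.159 /s, csat = 17 mM)

- percent here means starting material units held: one side product counts as two
- a step written with two of one species runs at k times the square of its concentration and takes two of it each time
- at the start none of partner is dissolved
- run time (flask): 12 min

- the target standing at 12 min, as a percentage of the starting material charged
- concentration of partner in solution at 12 min, in percent of saturation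

Starting material is lost by two routes, so this reckoning follows what is left of it. While it is being used, the gas supply balances the partner's use at about 0.159 /s/(0.159 /s+1.70 /M/s·0.050 M) = 65.2% of saturation; this level, taken at the charge, is kept throughout.

The crossing level c×, the concentration of starting material at which both routes take it equally, is then 1.70 /M/s·c(partner)/(2·0.276 /M/s) = 34.1 mM. Each unit lost becomes target with the share c×/(c×+c(starting material)), the instantaneous selectivity. Summed from the charge c₀ downward, this gives y = (c×/c₀)·ln(1+c₀/c×).

In the flask the charge stands 1.47 times c×, higher than the crossing level, so the side product takes the larger share at first. In the first neighbour, holding 0.013 M, c× is 46.0 mM. Its charge is lower than that, so on this reckoning, with the partner at its held level, the target takes the larger share.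

For the flask, y comes to 61.6%. With both routes running at the held partner level, starting material has a first half-life near 18.1 s, and the transfer has one of 4.36 s. Both are shorter than 12 min, so this reckoning expects saturation at the end.

The forecast gives 60% and 100%, a little lower in y than this reckoning, holding that “the yield is fixed purely by the competition between the two routes”.

The flask gives 60.4% and 100%.

The side-product step is the main reason for the flask's shortfall: without it, the target stands at 100% and not 60.4%. The reading time makes no difference, with 60.4% at 120 min. From c×, the flask's y was 61.6%, which is 1.2 percentage points from the result.

In the second neighbour, holding 0.085 M, c× falls to 27.4 mM, which gives y = 45.5%. The computed result is 47.0%.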